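Numbering: C1 ketone, C2=C3(Me), cyclobutane C4/C5/C11/C10 (C10 quaternary), C6 CMe2, C7–C9 oxygenated. Everything rests on cutting C1–C11, the bond from the enone carbonyl to a cyclobutane methine. The key step joins these two electrophilic carbons by nickel-catalysed decarboxylative acyl cross-electrophile coupling: a C11 radical from an N-acyloxyphthalimide meets a C1 acylnickel from an S-2-pyridyl thioester, closing the cyclohexenone and fixing C11. It exploits the bicyclo[4.1.1]octene precursor, whose C6–C9 bridge holds the (Z)-enoyl arm on C4 and the C11 radical 1,3-diaxial on one cyclobutane face. The precursor arises from a cyclopentanone by Wolff ring contraction.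

Key step: step 16

Remark: TBS = tert-butyldimethylsilyl, TMS = trimethylsilyl; C7 is the carbinol carbon next to C6, C9 the one next to C10; "longipinane" names use the numbering above.
Remark: C11 of compounds 20–25 is drawn without configuration; either epimer or a mixture serves, because the key step passes through the C11 radical.

Step 1
Reactants: 1 but-2-yn-1-ol
Product: 3 (2Z)-3-iodobut-2-en-1-ol, via cyclic vinylalanate 2 (not isolated)
Conditions: NaAlH2(OCH2CH2OMe)2, Et2O, 0 °C to rt; EtOAc; then I2, THF, −78 °C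
Reagents that add atoms: iodine, [I][I]
Why: Alkoxide-directed trans-hydroalumination places aluminium on C3 in a five-membered alanate, and iodinolysis with retention should give the (Z)-vinyl iodide (hydroalumination–iodination).

Step 2
Reactants: 3 (2Z)-3-iodobut-2-en-1-ol
Product: 4 tert-butyl{[(2Z)-3-iodobut-2-en-1-yl]oxy}dimethylsilane
Conditions: TBSCl, imidazole, DMF, rt
Reagents that add atoms: tert-butyldimethylsilyl chloride, CC(C)(C)[Si](C)(C)Cl
Why: Silylation masks the future C1 oxygen for the organometallic, Lewis-acid and strong-base steps.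

Step 3
Reactants: 4 tert-butyl{[(2Z)-3-iodobut-2-en-1-yl]oxy}dimethylsilane; 5 2-methylcyclopent-2-en-1-one
Product: 8 trimethyl({(3R)-2-methyl-3-[(2Z)-4-(TBSO)but-2-en-2-yl]cyclopent-1-en-1-yl}oxy)silane, via alkenylmagnesium chloride 6 (not isolated), via magnesium enolate 7 (not isolated)
Conditions: i-PrMgCl·LiCl, THF, −20 °C; then 5, Cu(OTf)2 (3 mol %), chiral C2-symmetric 1,3-diaryl-4,5-diphenyl-4,5-dihydroimidazolium chloride (NHC precursor, 4 mol %, enantiomer selected for the 3R product), t-BuOMe, −78 °C; then Me3SiCl, Et3N, −78 °C to rt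
Reagents that add atoms: chlorotrimethylsilane, C[Si](C)(C)Cl
Why: Iodine–magnesium exchange keeps the alkene geometry, the copper–NHC-catalysed asymmetric conjugate addition sets C4 under ligand control, and O-silylation fixes the regiodefined enolate (asymmetric conjugate addition with enolate trapping).

Step 4
Reactants: 8 trimethyl({(3R)-2-methyl-3-[(2Z)-4-(TBSO)but-2-en-2-yl]cyclopent-1-en-1-yl}oxy)silane; 9 (2E)-but-2-enal
Product: 10 (2S,3R)-2-[(1R,2E)-1-hydroxybut-2-en-1-yl]-2-methyl-3-[(2Z)-4-(TBSO)but-2-en-2-yl]cyclopentan-1-one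
Conditions: BF3·OEt2, CH2Cl2, −78 °C; aq. NaHCO3
Reagents that add atoms: none
Why: Mukaiyama aldol addition: the BF3-bound enal is attacked 1,2 on the ring face opposite the C4 arm (sets C10), and in the open antiperiplanar transition state the propenyl group should sit outside the ring beside the C10 methyl group (sets C9).

Step 5
Reactants: 10 (2S,3R)-2-[(1R,2E)-1-hydroxybut-2-en-1-yl]-2-methyl-3-[(2Z)-4-(TBSO)but-2-en-2-yl]cyclopentan-1-one
Product: 11 (2S,3R)-2-[(1R,2E)-1-(TBSO)but-2-en-1-yl]-2-methyl-3-[(2Z)-4-(TBSO)but-2-en-2-yl]cyclopentan-1-one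
Conditions: TBSOTf, 2,6-lutidine, CH2Cl2, −78 to 0 °C
Reagents that add atoms: tert-butyldimethylsilyl triflate, CC(C)(C)[Si](C)(C)OS(=O)(=O)C(F)(F)F
Why: Silylation of the hindered aldol hydroxyl blocks retro-aldol cleavage and protects O9 through the following steps.

Step 6
Reactants: 11 (2S,3R)-2-[(1R,2E)-1-(TBSO)but-2-en-1-yl]-2-methyl-3-[(2Z)-4-(TBSO)but-2-en-2-yl]cyclopentan-1-one
Product: 13 (4R,5S)-5-[(1R,2E)-1-(TBSO)but-2-en-1-yl]-5-methyl-4-[(2Z)-4-(TBSO)but-2-en-2-yl]cyclopent-2-en-1-one, via trimethylsilyl enol ether 12 (not isolated)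
Conditions: LiN(i-Pr)2, Me3SiCl, THF, −78 °C; then Pd(OAc)2 (10 mol %), O2 (1 atm), DMSO, rt
Reagents that add atoms: none
Why: Saegusa–Ito dehydrogenation: C10 is quaternary, so enolisation and palladium-mediated β-hydride elimination can only run towards C11/C5.

Step 7
Reactants: 13 (4R,5S)-5-[(1R,2E)-1-(TBSO)but-2-en-1-yl]-5-methyl-4-[(2Z)-4-(TBSO)but-2-en-2-yl]cyclopent-2-en-1-one; 14 trimethyl(3-methylbut-2-en-1-yl)silane
Product: 15 (2S,3R,4R)-2-[(1R,2E)-1-(TBSO)but-2-en-1-yl]-2-methyl-4-(2-methylbut-3-en-2-yl)-3-[(2Z)-4-(TBSO)but-2-en-2-yl]cyclopentan-1-one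
Conditions: TiCl4, CH2Cl2, −78 °C; then H2O
Reagents that add atoms: none
Why: Hosomi–Sakurai conjugate addition: the allylsilane reacts through its γ-carbon, placing the CMe2–CH=CH2 group (C6) on C5 opposite the adjacent C4 arm and hence cis to the C10 silyloxybutenyl chain.

Step 8
Reactants: 15 (2S,3R,4R)-2-[(1R,2E)-1-(TBSO)but-2-en-1-yl]-2-methyl-4-(2-methylbut-3-en-2-yl)-3-[(2Z)-4-(TBSO)but-2-en-2-yl]cyclopentan-1-one
Product: 16 2-(TBSO)-1,5,5-trimethyl-9-[(2Z)-4-(TBSO)but-2-en-2-yl]bicyclo[4.2.1]non-3-en-8-one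
Conditions: RuCl2(=CHPh)(PCy3)(SIMes) (second-generation Grubbs catalyst, 10 mol %), toluene, 80 °C
Reagents that add atoms: none
Why: Ring-closing metathesis of the two cis-oriented alkenyl arms forms the C7=C8 bond and the seven-membered ring with loss of propene; the trisubstituted side-chain alkene cannot close an unstrained ring and stays untouched.

Step 9
Reactants: 16 2-(TBSO)-1,5,5-trimethyl-9-[(2Z)-4-(TBSO)but-2-en-2-yl]bicyclo[4.2.1]non-3-en-8-one
Product: 18 7-diazo-2-(TBSO)-1,5,5-trimethyl-9-[(2Z)-4-(TBSO)but-2-en-2-yl]bicyclo[4.2.1]non-3-en-8-one, via trifluoroacetyl ketone 17 (not isolated)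
Conditions: LiN(SiMe3)2, THF, −78 °C; CF3CO2CH2CF3; then MeSO2N3, Et3N, H2O (1 equiv), MeCN, rt
Reagents that add atoms: methanesulfonyl azide, CS(=O)(=O)N=[N+]=[N-]
Why: Detrifluoroacetylative diazo transfer: the ketone is enolisable only at C11, and the activated 1,3-dicarbonyl takes up N2 from the sulfonyl azide with loss of the trifluoroacetyl group.

Step 10
Reactants: 18 7-diazo-2-(TBSO)-1,5,5-trimethyl-9-[(2Z)-4-(TBSO)but-2-en-2-yl]bicyclo[4.2.1]non-3-en-8-one
Product: 20 2-(TBSO)-1,5,5-trimethyl-8-[(2Z)-4-(TBSO)but-2-en-2-yl]bicyclo[4.1.1]oct-3-ene-7-carboxylic acid, via ketene 19 (not isolated)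
Conditions: hν (365 nm), THF/H2O 9:1, rt
Reagents that add atoms: water, O
Why: Photochemical Wolff rearrangement of the s-cis-locked diazoketone: C10 migrates with retention to the carbene carbon C11, contracting the two-carbon bridge to the cyclobutane, and water traps the ketene.

Step 11
Reactants: 20 2-(TBSO)-1,5,5-trimethyl-8-[(2Z)-4-(TBSO)but-2-en-2-yl]bicyclo[4.1.1]oct-3-ene-7-carboxylic acid
Product: 21 1,3-dioxoisoindolin-2-yl 2-(TBSO)-1,5,5-trimethyl-8-[(2Z)-4-(TBSO)but-2-en-2-yl]bicyclo[4.1.1]oct-3-ene-7-carboxylate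
Conditions: N-hydroxyphthalimide, N,N'-diisopropylcarbodiimide, DMAP (cat.), CH2Cl2, rt
Reagents that add atoms: N-hydroxyphthalimide, O=C1N(O)C(=O)c2ccccc12
Why: Carbodiimide esterification converts the C11 acid into the redox-active ester that later releases the C11 radical.

Step 12
Reactants: 21 1,3-dioxoisoindolin-2-yl 2-(TBSO)-1,5,5-trimethyl-8-[(2Z)-4-(TBSO)but-2-en-2-yl]bicyclo[4.1.1]oct-3-ene-7-carboxylate
Product: 22 1,3-dioxoisoindolin-2-yl 2-(TBSO)-8-[(2Z)-4-hydroxybut-2-en-2-yl]-1,5,5-trimethylbicyclo[4.1.1]oct-3-ene-7-carboxylate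
Conditions: HF·pyridine, pyridine, THF, 0 °C
Reagents that add atoms: none
Why: Buffered fluoride should cleave the unhindered primary allylic silyl ether much faster than the neopentyl-type secondary one at C9.

Step 13
Reactants: 22 1,3-dioxoisoindolin-2-yl 2-(TBSO)-8-[(2Z)-4-hydroxybut-2-en-2-yl]-1,5,5-trimethylbicyclo[4.1.1]oct-3-ene-7-carboxylate
Product: 23 1,3-dioxoisoindolin-2-yl 2-(TBSO)-1,5,5-trimethyl-8-[(2Z)-4-oxobut-2-en-2-yl]bicyclo[4.1.1]oct-3-ene-7-carboxylate
Conditions: Dess–Martin periodinane, NaHCO3, CH2Cl2, 0 °C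
Reagents that add atoms: none
Why: Buffered Dess–Martin oxidation should give the (Z)-enal without alkene isomerisation and leaves the redox-active ester untouched.

Step 14
Reactants: 23 1,3-dioxoisoindolin-2-yl 2-(TBSO)-1,5,5-trimethyl-8-[(2Z)-4-oxobut-2-en-2-yl]bicyclo[4.1.1]oct-3-ene-7-carboxylate
Product: 24 (2Z)-3-{7-[(1,3-dioxoisoindolin-2-yl)oxycarbonyl]-2-(TBSO)-1,5,5-trimethylbicyclo[4.1.1]oct-3-en-8-yl}but-2-enoic acid
Conditions: NaClO2, NaH2PO4, 2-methylbut-2-ene, t-BuOH/H2O, 0 °C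
Reagents that add atoms: sodium chlorite, [Na+].[O-]Cl=O
Why: Pinnick oxidation takes the enal to the acid under mildly acidic conditions that keep the (Z)-alkene and the N-acyloxyphthalimide intact.

Step 15
Reactants: 24 (2Z)-3-{7-[(1,3-dioxoisoindolin-2-yl)oxycarbonyl]-2-(TBSO)-1,5,5-trimethylbicyclo[4.1.1]oct-3-en-8-yl}but-2-enoic acid
Product: 25 1,3-dioxoisoindolin-2-yl 2-(TBSO)-1,5,5-trimethyl-8-[(2Z)-4-oxo-4-(pyridin-2-ylsulfanyl)but-2-en-2-yl]bicyclo[4.1.1]oct-3-ene-7-carboxylate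
Conditions: 2,2'-dipyridyl disulfide, PPh3, CH2Cl2, rt, dark
Reagents that add atoms: 2,2'-dipyridyl disulfide, c1ccc(SSc2ccccn2)nc1
Why: Redox condensation (Mukaiyama-type thioesterification) activates C1 as the S-2-pyridyl thioester under neutral conditions.

Step 16
Reactants: 25 1,3-dioxoisoindolin-2-yl 2-(TBSO)-1,5,5-trimethyl-8-[(2Z)-4-oxo-4-(pyridin-2-ylsulfanyl)but-2-en-2-yl]bicyclo[4.1.1]oct-3-ene-7-carboxylate
Product: 26 (4R,5S,9R,10R,11R)-9-(TBSO)longipina-2,7-dien-1-one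
Conditions: NiBr2(MeOCH2CH2OMe) (10 mol %), 4,4'-di-tert-butyl-2,2'-bipyridine (12 mol %), Zn powder (3 equiv), THF/N,N-dimethylacetamide, rt, 5 mM
Reagents that add atoms: none
Why: Zerovalent nickel inserts into the C(acyl)–S bond to give an acylnickel thiolate, while single-electron reduction of the N-acyloxyphthalimide by low-valent nickel or zinc and loss of CO2 gives the secondary cyclobutyl radical at C11, which is captured by the tethered acylnickel before reductive elimination forms C1–C11. The closest known reaction is the nickel-catalysed decarboxylative cross-electrophile coupling of N-hydroxyphthalimide esters with S-2-pyridyl thioesters to ketones, run here intramolecularly at high dilution. The cyclohexenone closes by radical capture at nickel to a seven-membered acyl(alkyl)nickelacycle followed by C(sp3)–C(acyl) reductive elimination. The only new stereocentre, C11, is fixed by the tether, because the bond can form only on the cyclobutane face that carries the C4 arm, and the planar radical lets both C11 epimers of 25 converge. The step needs ring closure to outrun hydrogen abstraction, dimerisation and thioester reduction; the C6–C9 bridge keeps C4 and C11 1,3-diaxial, the (Z)-C2=C3 bond holds C1 within reach, and radical addition to C2=C3 or C7=C8 would require four-membered or 5-endo closures.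

Step 17
Reactants: 26 (4R,5S,9R,10R,11R)-9-(TBSO)longipina-2,7-dien-1-one
Product: 27 (4R,5S,9R,10R,11R)-9-hydroxylongipina-2,7-dien-1-one
Conditions: HF·pyridine, THF, rt to 40 °C
Reagents that add atoms: none
Why: Unbuffered fluoride removes the hindered secondary silyl ether; the bridged enone has no acid-labile group.

Step 18
Reactants: 27 (4R,5S,9R,10R,11R)-9-hydroxylongipina-2,7-dien-1-one; 28 angelic anhydride
Product: 29 (4R,5S,9R,10R,11R)-9-angeloyloxylongipina-2,7-dien-1-one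
Conditions: LiN(SiMe3)2, THF, −78 °C; then 28, −78 to 0 °C
Reagents that add atoms: none
Why: Acylation of the lithium alkoxide by the anhydride at low temperature esterifies the hindered O9 without the nucleophilic catalysts that isomerise angelates to tiglates.

Step 19
Reactants: 29 (4R,5S,9R,10R,11R)-9-angeloyloxylongipina-2,7-dien-1-one
Product: 30 (4R,5S,7S,8S,9S,10R,11R)-9-angeloyloxy-7,8-dihydroxylongipin-2-en-1-one
Conditions: OsO4 (5 mol %), N-methylmorpholine N-oxide, acetone/H2O, 0 °C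
Reagents that add atoms: N-methylmorpholine N-oxide, C[N+]1([O-])CCOCC1; water, O
Why: Upjohn dihydroxylation: OsO4 should attack the electron-rich C7=C8 bond rather than the enone or the angelate, syn and from the face opposite the allylic C9 ester, setting C7 and C8 cis to each other and trans to O9.

Step 20
Reactants: 30 (4R,5S,7S,8S,9S,10R,11R)-9-angeloyloxy-7,8-dihydroxylongipin-2-en-1-one; 31 3-methylbutanoyl chloride
Product: 32 (4R,5S,7S,8S,9S,10R,11R)-9-angeloyloxy-7-hydroxy-8-(3-methylbutanoyloxy)longipin-2-en-1-one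
Conditions: 2-aminoethyl diphenylborinate (10 mol %), i-Pr2NEt, MeCN, 0 °C
Reagents that add atoms: none
Why: Borinic acid-catalysed monoacylation of the cis-diol should acylate the less hindered O8, since O7 is neopentyl-type next to C6.

Compound list
1 | but-2-yn-1-ol | CC#CCO | starting material
2 | sodium cyclic vinylalanate (Al bound to C3 and to the alkoxide oxygen, two 2-methoxyethoxy ligands) | [Na+].CC1=CCO[Al-]1(OCCOC)OCCOC | intermediate (not isolated)
3 | (2Z)-3-iodobut-2-en-1-ol | C/C(I)=C/CO | intermediate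
4 | tert-butyl{[(2Z)-3-iodobut-2-en-1-yl]oxy}dimethylsilane | C/C(I)=C/CO[Si](C)(C)C(C)(C)C | intermediate
5 | 2-methylcyclopent-2-en-1-one | CC1=CCCC1=O | starting material
6 | [(2Z)-4-(TBSO)but-2-en-2-yl]magnesium chloride | C/C([Mg]Cl)=C/CO[Si](C)(C)C(C)(C)C | intermediate (not isolated)
7 | chloromagnesium (3R)-2-methyl-3-[(2Z)-4-(TBSO)but-2-en-2-yl]cyclopent-1-en-1-olate | CC1=C(O[Mg]Cl)CC[C@@H]1/C(C)=C\CO[Si](C)(C)C(C)(C)C | intermediate (not isolated)
8 | trimethyl({(3R)-2-methyl-3-[(2Z)-4-(TBSO)but-2-en-2-yl]cyclopent-1-en-1-yl}oxy)silane | CC1=C(O[Si](C)(C)C)CC[C@@H]1/C(C)=C\CO[Si](C)(C)C(C)(C)C | intermediate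
9 | (2E)-but-2-enal | C/C=C/C=O | starting material
10 | (2S,3R)-2-[(1R,2E)-1-hydroxybut-2-en-1-yl]-2-methyl-3-[(2Z)-4-(TBSO)but-2-en-2-yl]cyclopentan-1-one | C/C=C/[C@@H](O)[C@@]1(C)C(=O)CC[C@@H]1/C(C)=C\CO[Si](C)(C)C(C)(C)C | intermediate
11 | (2S,3R)-2-[(1R,2E)-1-(TBSO)but-2-en-1-yl]-2-methyl-3-[(2Z)-4-(TBSO)but-2-en-2-yl]cyclopentan-1-one | C/C=C/[C@@H](O[Si](C)(C)C(C)(C)C)[C@@]1(C)C(=O)CC[C@@H]1/C(C)=C\CO[Si](C)(C)C(C)(C)C | intermediate
12 | trimethylsilyl enol ether of 11 (enol double bond towards the ring CH2) | C/C=C/[C@@H](O[Si](C)(C)C(C)(C)C)[C@@]1(C)C(O[Si](C)(C)C)=CC[C@@H]1/C(C)=C\CO[Si](C)(C)C(C)(C)C | intermediate (not isolated)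
13 | (4R,5S)-5-[(1R,2E)-1-(TBSO)but-2-en-1-yl]-5-methyl-4-[(2Z)-4-(TBSO)but-2-en-2-yl]cyclopent-2-en-1-one | C/C=C/[C@@H](O[Si](C)(C)C(C)(C)C)[C@@]1(C)C(=O)C=C[C@@H]1/C(C)=C\CO[Si](C)(C)C(C)(C)C | intermediate
14 | trimethyl(3-methylbut-2-en-1-yl)silane | CC(C)=CC[Si](C)(C)C | starting material
15 | (2S,3R,4R)-2-[(1R,2E)-1-(TBSO)but-2-en-1-yl]-2-methyl-4-(2-methylbut-3-en-2-yl)-3-[(2Z)-4-(TBSO)but-2-en-2-yl]cyclopentan-1-one | C/C=C/[C@@H](O[Si](C)(C)C(C)(C)C)[C@@]1(C)C(=O)C[C@@H](C(C)(C)C=C)[C@@H]1/C(C)=C\CO[Si](C)(C)C(C)(C)C | intermediate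
16 | 2-(TBSO)-1,5,5-trimethyl-9-[(2Z)-4-(TBSO)but-2-en-2-yl]bicyclo[4.2.1]non-3-en-8-one (OTBS on the ring face turned to the two-carbon bridge; C9 arm syn to the two-carbon bridge) | CC(C)(C)[Si](C)(C)O[C@@H]1/C=C\C(C)(C)[C@@H]2CC(=O)[C@@]1(C)[C@H]2/C(C)=C\CO[Si](C)(C)C(C)(C)C | intermediate
17 | 7-(trifluoroacetyl) derivative of 16 | CC(C)(C)[Si](C)(C)O[C@@H]1/C=C\C(C)(C)[C@@H]2C(C(=O)C(F)(F)F)C(=O)[C@@]1(C)[C@H]2/C(C)=C\CO[Si](C)(C)C(C)(C)C | intermediate (not isolated)
18 | 7-diazo derivative of 16 | CC(C)(C)[Si](C)(C)O[C@@H]1/C=C\C(C)(C)[C@@H]2C(=[N+]=[N-])C(=O)[C@@]1(C)[C@H]2/C(C)=C\CO[Si](C)(C)C(C)(C)C | intermediate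
19 | ketene, {2-(TBSO)-1,5,5-trimethyl-8-[(2Z)-4-(TBSO)but-2-en-2-yl]bicyclo[4.1.1]oct-3-en-7-ylidene}methanone | CC(C)(C)[Si](C)(C)O[C@@H]1/C=C\C(C)(C)[C@@H]2C(=C=O)[C@@]1(C)[C@H]2/C(C)=C\CO[Si](C)(C)C(C)(C)C | intermediate (not isolated)
20 | 2-(TBSO)-1,5,5-trimethyl-8-[(2Z)-4-(TBSO)but-2-en-2-yl]bicyclo[4.1.1]oct-3-ene-7-carboxylic acid (C8 arm anti to the four-carbon bridge; C7 = C11 open) | CC(C)(C)[Si](C)(C)O[C@@H]1/C=C\C(C)(C)[C@@H]2C(C(=O)O)[C@@]1(C)[C@H]2/C(C)=C\CO[Si](C)(C)C(C)(C)C | intermediate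
21 | 1,3-dioxoisoindolin-2-yl ester of 20 | CC(C)(C)[Si](C)(C)O[C@@H]1/C=C\C(C)(C)[C@@H]2C(C(=O)ON3C(=O)c4ccccc4C3=O)[C@@]1(C)[C@H]2/C(C)=C\CO[Si](C)(C)C(C)(C)C | intermediate
22 | primary allylic alcohol (side chain (2Z)-4-hydroxybut-2-en-2-yl) | CC(C)(C)[Si](C)(C)O[C@@H]1/C=C\C(C)(C)[C@@H]2C(C(=O)ON3C(=O)c4ccccc4C3=O)[C@@]1(C)[C@H]2/C(C)=C\CO | intermediate
23 | (Z)-enal (side chain (2Z)-4-oxobut-2-en-2-yl) | CC(C)(C)[Si](C)(C)O[C@@H]1/C=C\C(C)(C)[C@@H]2C(C(=O)ON3C(=O)c4ccccc4C3=O)[C@@]1(C)[C@H]2/C(C)=C\C=O | intermediate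
24 | (Z)-enoic acid | CC(C)(C)[Si](C)(C)O[C@@H]1/C=C\C(C)(C)[C@@H]2C(C(=O)ON3C(=O)c4ccccc4C3=O)[C@@]1(C)[C@H]2/C(C)=C\C(=O)O | intermediate
25 | S-pyridin-2-yl (Z)-enethioate bearing the C11 N-acyloxyphthalimide | CC(C)(C)[Si](C)(C)O[C@@H]1/C=C\C(C)(C)[C@@H]2C(C(=O)ON3C(=O)c4ccccc4C3=O)[C@@]1(C)[C@H]2/C(C)=C\C(=O)Sc3ccccn3 | intermediate
26 | (4R,5S,9R,10R,11R)-9-(TBSO)longipina-2,7-dien-1-one | CC(C)(C)[Si](C)(C)O[C@@H]1/C=C\C(C)(C)[C@@H]2[C@H]3C(=O)C=C(C)[C@@H]2[C@@]13C | intermediate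
27 | (4R,5S,9R,10R,11R)-9-hydroxylongipina-2,7-dien-1-one | O[C@@H]1/C=C\C(C)(C)[C@@H]2[C@H]3C(=O)C=C(C)[C@@H]2[C@@]13C | intermediate
28 | angelic anhydride, (2Z)-2-methylbut-2-enoic anhydride | C/C=C(/C)C(=O)OC(=O)/C(C)=C\C | starting material
29 | (4R,5S,9R,10R,11R)-9-angeloyloxylongipina-2,7-dien-1-one | C/C=C(/C)C(=O)O[C@@H]1/C=C\C(C)(C)[C@@H]2[C@H]3C(=O)C=C(C)[C@@H]2[C@@]13C | intermediate
30 | (4R,5S,7S,8S,9S,10R,11R)-9-angeloyloxy-7,8-dihydroxylongipin-2-en-1-one | C/C=C(/C)C(=O)O[C@@H]1[C@@H](O)[C@@H](O)C(C)(C)[C@@H]2[C@H]3C(=O)C=C(C)[C@@H]2[C@@]13C | intermediate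
31 | 3-methylbutanoyl chloride | CC(C)CC(=O)Cl | starting material
32 | (4R,5S,7S,8S,9S,10R,11R)-9-angeloyloxy-7-hydroxy-8-(3-methylbutanoyloxy)longipin-2-en-1-one | C/C=C(/C)C(=O)O[C@@H]1[C@@H](OC(=O)CC(C)C)[C@@H](O)C(C)(C)[C@@H]2[C@H]3C(=O)C=C(C)[C@@H]2[C@@]13C | target

Total step count: 20. Longest linear sequence: 20 steps (1 to 32).

Steps most likely to fail

Step 16. The C11 radical may be quenched by hydrogen abstraction or intermolecular coupling before the tethered acylnickel captures it. The fallback sets out from enal 23 and returns at 26: a chromium dichloride-mediated decarboxylative Nozaki–Hiyama–Kishi-type addition (CrCl2, Me3SiCl, THF/DMF, rt) lets divalent chromium capture the C11 radical, and the alkylchromium should add 1,2 to the tethered (Z)-enal to give the tricyclic allylic alcohol F1 (C1 carbinol, either epimer). MnO2 in CH2Cl2 then oxidises F1 to 26.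

Step 3. Transfer of the hindered trisubstituted alkenyl group may be slow and poorly face-selective under the chiral copper catalyst.

Step 4. Facial discrimination at the aldehyde carbon may be poor, giving C9 epimers, and 1,4-addition to the enal may compete. The fallback sets out from 8 and returns at 10: Lewis acid-mediated C-acylation of 8 with (E)-but-2-enoyl chloride (ZnCl2, CH2Cl2, −20 °C) gives the 1,3-diketone F2. A Corey–Bakshi–Shibata reduction (B-methyl oxazaborolidine enantiomer selected for the 1R carbinol, catecholborane, toluene, −78 °C) then reduces the conjugated ketone under reagent control to 10; the hindered ring ketone should react more slowly.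

Further compounds
F1 | step 16 | 9-(TBSO)longipina-2,7-dien-1-ol (C1 carbinol, configuration at C1 open) | CC(C)(C)[Si](C)(C)O[C@@H]1/C=C\C(C)(C)[C@@H]2[C@H]3C(O)C=C(C)[C@@H]2[C@@]13C
F2 | step 4 | (2R,3R)-2-[(2E)-but-2-enoyl]-2-methyl-3-[(2Z)-4-(TBSO)but-2-en-2-yl]cyclopentan-1-one | C/C=C/C(=O)[C@@]1(C)C(=O)CC[C@@H]1/C(C)=C\CO[Si](C)(C)C(C)(C)C
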